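**Retrosynthetic overview**

1. Feature: C1, the quaternary carbinol carrying C7H2OBz, is the sp3 carbon of a latent para-quinol. In dienone 4 the arms C2=C3 and C6=C5, both conjugated to the C4 carbonyl, are enantiotopic, so one epoxidation makes C1, C2 and C3 stereogenic at once.
2. Disconnections: 13 ⇒ C5–OH benzoylation of triol 12 ⇒ acetonide 11 ⇒ allylic alcohol 9 ⇒ (Wharton) 2,3-epoxy-4-ketone 7 ⇒ (OsO4 on C5=C6, then acetonide) epoxy enone 5 ⇒ (desymmetrising epoxidation) para-quinol 4 ⇒ (PhI(OAc)2) phenol 3 ⇒ 4-hydroxybenzyl alcohol 1 + benzoic acid 2.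
3. Rings: the six-membered carbocycle is the arene ring of 1 throughout. The oxirane (closed in step 3, opened in step 6) and the dioxolane (closed in step 5, opened in step 8) are temporary.

Key step: step 3

Numbering and faces: ring atoms keep the target numbers in all intermediates (C1 quaternary, C7 = CH2OBz, C3=C4 the final alkene). With the ring drawn flat and C1→C6 clockwise, β is towards the viewer. The target, read as (1R,2S,5S,6S), has C1–OH and C2–O β and C5–O, C6–O and C7 α.

Assumption: the sense of arm selection by the cinchona-derived amine cannot be derived with certainty from simple cyclic enones. The route is written with the pseudoenantiomer that gives the configuration drawn, to be chosen by a pilot run.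

**Route**

Step 1
Reactants: 1 4-hydroxybenzyl alcohol; 2 benzoic acid
Product: 3 4-hydroxybenzyl benzoate
Conditions: PPh3, DIAD, THF, 0 °C to rt
Reagents that add atoms: benzoic acid (2), O=C(O)c1ccccc1
Why: Mitsunobu esterification, in which the alkoxyphosphonium ion of the benzylic alcohol is displaced by benzoate while the far less acidic phenol stays out of the reaction, so only the benzylic hydroxyl is esterified.

Step 2
Reactants: 3 4-hydroxybenzyl benzoate
Product: 4 (1-hydroxy-4-oxocyclohexa-2,5-dien-1-yl)methyl benzoate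
Conditions: PhI(OAc)2 (trivalent iodine), MeCN/H2O (4:1), 0 °C
Reagents that add atoms: water, O
Why: Oxidative dearomatisation of a para-substituted phenol, in which the aryloxy-iodane ionises and water adds at the para carbon to give the achiral para-quinol with the benzoate untouched.

Step 3
Reactants: 4 (1-hydroxy-4-oxocyclohexa-2,5-dien-1-yl)methyl benzoate
Product: 5 [(1S,2S,6R)-2-hydroxy-5-oxo-7-oxabicyclo[4.1.0]hept-3-en-2-yl]methyl benzoate (2β,3β-epoxide syn to the C1β hydroxyl)
Conditions: 9-amino-9-deoxy-epi-quinidine or 9-amino-9-deoxy-epi-quinine (20 mol%, the pseudoenantiomer that delivers 5), CF3CO2H (40 mol%), 50% aq. H2O2 (1.2 equiv), dioxane, 30 °C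
Reagents that add atoms: hydrogen peroxide, OO
Why: Proposed new method: the primary amine condenses with the C4 ketone to a cross-conjugated iminium ion, hydrogen peroxide held by the protonated quinuclidine adds in conjugate fashion at C2 (C2–O), and the β-hydroperoxy enamine closes the oxirane by attack of C3 on the proximal peroxide oxygen with loss of water (C3–O, 3-exo-tet at oxygen), after which hydrolysis frees 5 and the amine. The closest known reaction types are the primary-amine-salt-catalysed asymmetric Weitz–Scheffer epoxidation of cyclic enones with H2O2 and the hydroxyl-directed nucleophilic epoxidation of para-quinols; their combination on a prochiral dienone is the new element. The oxirane is necessarily cis-fused, so C2 and C3 are set together, and their face is that of the C1 hydroxyl, which hydrogen-bonds the incoming peroxide. C1 becomes stereogenic only through the choice of arm, which falls to the catalyst: once the hydroxyl has fixed the ring face, the hydroxyl-syn faces of the two β-carbons C2 and C6 are enantiotopic, and the chiral ammonium ion pair should deliver peroxide to one of them. The step needs arm selectivity (catalyst), syn facial selectivity (C1–OH) and mono-epoxidation; the last is secured by the small excess of H2O2 and by the surviving arm of 5 offering the catalyst only its mismatched hydroxyl-syn face.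

Step 4
Reactants: 5 [(1S,2S,6R)-2-hydroxy-5-oxo-7-oxabicyclo[4.1.0]hept-3-en-2-yl]methyl benzoate
Product: 6 [(1S,2R,3S,4R,6R)-2,3,4-trihydroxy-5-oxo-7-oxabicyclo[4.1.0]heptan-2-yl]methyl benzoate (C5α,C6α-diol)
Conditions: OsO4 (5 mol%), NMO, citric acid, t-BuOH/H2O (1:1), rt
Reagents that add atoms: osmium tetroxide, O=[Os](=O)(=O)=O (both new oxygen atoms; recycled by N-methylmorpholine N-oxide, C[N+]1([O-])CCOCC1, and water, O)
Why: Upjohn cis-dihydroxylation, with citric acid to speed turnover on the electron-poor alkene; the [3+2] addition should occur on the face opposite to the allylic C1 hydroxyl (Kishi's rule) and to the cross-ring oxirane oxygen, setting C5 and C6 together as α.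

Step 5
Reactants: 6 [(1S,2R,3S,4R,6R)-2,3,4-trihydroxy-5-oxo-7-oxabicyclo[4.1.0]heptan-2-yl]methyl benzoate
Product: 7 5,6-O-isopropylidene acetal of 6 (target numbering 1S,2S,3R,5R,6S; dioxolane α and cis-fused)
Conditions: 2,2-dimethoxypropane, PPTS (cat.), acetone, rt
Reagents that add atoms: 2,2-dimethoxypropane, COC(C)(C)OC
Why: Acid-catalysed transketalisation, in which only the cis C5/C6 diol can close an unstrained cis-fused dioxolane, so the trans-disposed tertiary C1 hydroxyl stays free and the α-ketol is masked before the hydrazine step.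

Step 6
Reactants: 7 5,6-O-isopropylidene acetal of 6
Product: 9 [(3aS,4S,5S,7aS)-4,5-dihydroxy-2,2-dimethyl-3a,4,5,7a-tetrahydro-1,3-benzodioxol-4-yl]methyl benzoate, via epoxy hydrazone 8 (not isolated)
Conditions: N2H4·H2O (2.5 equiv), AcOH (0.5 equiv), MeOH, 0 °C to rt
Reagents that add atoms: hydrazine, NN (its nitrogen atoms stand in intermediate 8 and leave as N2)
Why: Wharton transposition, in which the hydrazone of the α,β-epoxy ketone opens the strained oxirane at C3–O to a vinyl diazene that loses N2, leaving C3=C4 and the C2β hydroxyl with its C2–O bond and configuration untouched; the acetonide oxygen at C5 is a far poorer leaving group than the oxirane oxygen, and buffered hydrazine at 0 °C should spare the primary benzoate.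

Step 7
Reactants: 9 [(3aS,4S,5S,7aS)-4,5-dihydroxy-2,2-dimethyl-3a,4,5,7a-tetrahydro-1,3-benzodioxol-4-yl]methyl benzoate; 10 benzoyl chloride
Product: 11 [(3aS,4S,5S,7aS)-5-(benzoyloxy)-4-hydroxy-2,2-dimethyl-3a,4,5,7a-tetrahydro-1,3-benzodioxol-4-yl]methyl benzoate
Conditions: BzCl (1.5 equiv), pyridine, DMAP (cat.), CH2Cl2, 0 °C
Reagents that add atoms: benzoyl chloride (10), O=C(Cl)c1ccccc1
Why: DMAP-catalysed acylation of the secondary allylic C2 hydroxyl, the only acylable one because the C1 hydroxyl is tertiary and the C5/C6 pair is masked; no stereocentre is touched, and a benzoyl group that had drifted from O7 to O2 in step 6 would be made good here.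

Step 8
Reactants: 11 [(3aS,4S,5S,7aS)-5-(benzoyloxy)-4-hydroxy-2,2-dimethyl-3a,4,5,7a-tetrahydro-1,3-benzodioxol-4-yl]methyl benzoate
Product: 12 [(1R,2S,5S,6S)-2-(benzoyloxy)-1,5,6-trihydroxycyclohex-3-en-1-yl]methyl benzoate
Conditions: AcOH/H2O (4:1), 40 °C
Reagents that add atoms: none
Why: Acid-catalysed acetal hydrolysis, in which the cis-fused dioxolane is cleaved by warm aqueous acetic acid, a medium in which benzoates should neither hydrolyse nor migrate at a useful rate.

Step 9
Reactants: 12 [(1R,2S,5S,6S)-2-(benzoyloxy)-1,5,6-trihydroxycyclohex-3-en-1-yl]methyl benzoate; 10 benzoyl chloride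
Product: 13 [(1R,2S,5S,6S)-2,5-bis(benzoyloxy)-1,6-dihydroxycyclohex-3-en-1-yl]methyl benzoate (target)
Conditions: BzCl (1.1 equiv), pyridine, CH2Cl2, −30 to 0 °C
Reagents that add atoms: benzoyl chloride (10), O=C(Cl)c1ccccc1
Why: Regioselective acylation: in the half-chair with the C1 CH2OBz group equatorial, the allylic C5 hydroxyl is pseudoequatorial and open, the C6 hydroxyl is axial and flanked by the fully substituted C1, and the C1 hydroxyl is tertiary, so one equivalent of BzCl at low temperature should acylate C5 only.

**Compound list**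

1 | 4-hydroxybenzyl alcohol | OCc1ccc(O)cc1 | starting material
2 | benzoic acid | O=C(O)c1ccccc1 | starting material
3 | 4-hydroxybenzyl benzoate | O=C(OCc1ccc(O)cc1)c1ccccc1 | intermediate
4 | (1-hydroxy-4-oxocyclohexa-2,5-dien-1-yl)methyl benzoate | O=C(OCC1(O)C=CC(=O)C=C1)c1ccccc1 | intermediate
5 | [(1S,2S,6R)-2-hydroxy-5-oxo-7-oxabicyclo[4.1.0]hept-3-en-2-yl]methyl benzoate | O=C(OC[C@]1(O)[C@H]2O[C@H]2C(=O)C=C1)c1ccccc1 | intermediate
6 | [(1S,2R,3S,4R,6R)-2,3,4-trihydroxy-5-oxo-7-oxabicyclo[4.1.0]heptan-2-yl]methyl benzoate | O=C(OC[C@]1(O)[C@H]2O[C@H]2C(=O)[C@H](O)[C@@H]1O)c1ccccc1 | intermediate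
7 | 5,6-O-isopropylidene acetal of 6 (target numbering 1S,2S,3R,5R,6S) | O=C(OC[C@]1(O)[C@H]2O[C@H]2C(=O)[C@@H]3OC(C)(C)O[C@H]13)c1ccccc1 | intermediate
8 | C4 hydrazone of 7 (epoxy hydrazone) | O=C(OC[C@]1(O)[C@H]2O[C@H]2C(=NN)[C@@H]3OC(C)(C)O[C@H]13)c1ccccc1 | intermediate (not isolated)
9 | [(3aS,4S,5S,7aS)-4,5-dihydroxy-2,2-dimethyl-3a,4,5,7a-tetrahydro-1,3-benzodioxol-4-yl]methyl benzoate | O=C(OC[C@]1(O)[C@@H](O)C=C[C@@H]2OC(C)(C)O[C@H]12)c1ccccc1 | intermediate
10 | benzoyl chloride | O=C(Cl)c1ccccc1 | starting material
11 | [(3aS,4S,5S,7aS)-5-(benzoyloxy)-4-hydroxy-2,2-dimethyl-3a,4,5,7a-tetrahydro-1,3-benzodioxol-4-yl]methyl benzoate | O=C(OC[C@]1(O)[C@@H](OC(=O)c2ccccc2)C=C[C@@H]3OC(C)(C)O[C@H]13)c1ccccc1 | intermediate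
12 | [(1R,2S,5S,6S)-2-(benzoyloxy)-1,5,6-trihydroxycyclohex-3-en-1-yl]methyl benzoate | O=C(OC[C@]1(O)[C@@H](OC(=O)c2ccccc2)C=C[C@H](O)[C@@H]1O)c1ccccc1 | intermediate
13 | [(1R,2S,5S,6S)-2,5-bis(benzoyloxy)-1,6-dihydroxycyclohex-3-en-1-yl]methyl benzoate | O=C(OC[C@]1(O)[C@@H](OC(=O)c2ccccc2)C=C[C@H](OC(=O)c2ccccc2)[C@@H]1O)c1ccccc1 | target

**Step count and risks**

Total steps: 9. Longest linear sequence: 9 steps (from 1).

Steps most likely to fail:

1. Step 3 (proposed new method). The catalyst may discriminate poorly between the two enone arms, giving low enantiomeric purity. Peroxide may also leak to the face anti to the hydroxyl, the mono-epoxide may be epoxidised again, or the cross-conjugated dienone may form its iminium ion too slowly. Fallback with known chemistry, setting out from 4: hydroxyl-directed Weitz–Scheffer epoxidation without a chiral catalyst (tert-butyl hydroperoxide, DBU, CH2Cl2, 0 °C) should give the syn-epoxide as a racemate of 5 and its enantiomer, [(1R,2R,6S)-2-hydroxy-5-oxo-7-oxabicyclo[4.1.0]hept-3-en-2-yl]methyl benzoate F1. The racemate is then resolved by preparative chromatography on a chiral stationary phase (amylose tris(3,5-dimethylphenylcarbamate) on silica). The route is rejoined at 5.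

2. Step 4. Osmylation may take place on the β face, pushed there by the CH2OBz group on the α side of C1, or the electron-poor alkene may react too slowly and the sensitive α,β-dihydroxy ketone may degrade. Fallback setting out from 5: the tertiary hydroxyl is silylated (TESOTf, 2,6-lutidine, CH2Cl2, −78 °C) to the C1 triethylsilyl ether of 5 F2, so that a bulky silyloxy group and the oxirane both shield the β face. Dihydroxylation (OsO4, NMO) should then give the C1 triethylsilyl ether of 6 F3. Acetalisation (2,2-dimethoxypropane, PPTS) gives the C1 triethylsilyl ether of 7 F4, and HF·pyridine in THF at 0 °C removes the silyl group. The route is rejoined at 7.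

3. Step 6. Hydrazine may cleave the primary benzoate, or the vinyl diazene may break down along unproductive paths, so that little allylic alcohol is formed. Fallback setting out from 7: the ketone is reduced (NaBH4, MeOH, −20 °C) to the C4 carbinol of 7 F5; either C4 epimer serves. The carbinol is converted with 1,1'-thiocarbonyldiimidazole and DMAP in ClCH2CH2Cl at 60 °C into its O-(imidazol-1-ylcarbonothioyl) derivative F6. Bu3SnH and AIBN in toluene at 80 °C then generate the C4 radical, which opens the adjacent oxirane to the C2 alkoxy radical and C3=C4 (Barton–McCombie-type radical epoxide fragmentation). The stannane is kept concentrated so that hydrogen transfer outruns β-scission. The route is rejoined at 9.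

**Further compounds**

F1 | step 3 | [(1R,2R,6S)-2-hydroxy-5-oxo-7-oxabicyclo[4.1.0]hept-3-en-2-yl]methyl benzoate (enantiomer of 5, formed with 5 as the racemate) | O=C(OC[C@@]1(O)[C@@H]2O[C@@H]2C(=O)C=C1)c1ccccc1
F2 | step 4 | [(1S,2S,6R)-5-oxo-2-(triethylsilyloxy)-7-oxabicyclo[4.1.0]hept-3-en-2-yl]methyl benzoate (C1 triethylsilyl ether of 5) | O=C(OC[C@]1(O[Si](CC)(CC)CC)[C@H]2O[C@H]2C(=O)C=C1)c1ccccc1
F3 | step 4 | C1 triethylsilyl ether of 6 | O=C(OC[C@]1(O[Si](CC)(CC)CC)[C@H]2O[C@H]2C(=O)[C@H](O)[C@@H]1O)c1ccccc1
F4 | step 4 | C1 triethylsilyl ether of 7 | O=C(OC[C@]1(O[Si](CC)(CC)CC)[C@H]2O[C@H]2C(=O)[C@@H]3OC(C)(C)O[C@H]13)c1ccccc1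
F5 | step 6 | C4 carbinol of 7 (epoxy alcohol, C4 configuration immaterial) | O=C(OC[C@]1(O)[C@H]2O[C@H]2C(O)[C@@H]3OC(C)(C)O[C@H]13)c1ccccc1
F6 | step 6 | C4 O-(imidazol-1-ylcarbonothioyl) derivative of F5 | O=C(OC[C@]1(O)[C@H]2O[C@H]2C(OC(=S)n4ccnc4)[C@@H]3OC(C)(C)O[C@H]13)c1ccccc1
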